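Don't read the left-handed product peak as capped at half of the charge. In the zeta run it stands at 73.0% after 4.00 min, so right-handed substrate has crossed over: a dynamic kinetic resolution.

| flask | left-handed substrate | right-handed substrate | reagent | free catalyst | racemization catalyst | remark | time |
|---|---|---|---|---|---|---|---|
| zeta | 0.20 M | 0.20 M | 2.5 equiv | 0.1 mol% | 7.4 mol% | run made earlier |  |
| Saturday's | 0.30 M | 0.30 M | 2.50 equiv | 0.1 mol% | 7.4 mol% |  | 6.0 min |
| Tuesday's | 0.30 M | 0.30 M | 2.50 equiv | 0.1 mol% | 2 mol% |  | 6.0 min |

zeta run (percent of the left-handed substrate and right-handed substrate together charged)

| time / min | left-handed product / % | right-handed product / % |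
|---|---|---|
| 0.667 | 33.1 | 1.7 |
| 1.33 | 50.7 | 4.4 |
| 2.00 | 58.1 | 2.6 |
| 3.00 | 66.7 | 3.8 |
| 4.00 | 73.0 | 4.3 |

(standard deviation of a reading: 1 percentage point)

- free catalyst is single-handed; left-handed substrate and right-handed substrate are mirror images of each other, charged as a racemate, each of them at the stated concentration
- the numbers in the tables scatter by 1 percentage point (one standard deviation)
- an excess is the difference of the two amounts in percent of their sum
- an excess is below zero if the other one leads
- no earlier run changes the charge of free catalyst; that part of a forecast is a guess
- no earlier run changes the charge of racemization catalyst; that part of a forecast is a guess

- the flask that ends with the higher excess of left-handed product over right-handed product in the product, or "neither" when 2 percentage points or less lies between them (Saturday's / Tuesday's / neither)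
- excess of left-handed product over right-handed product in the product at the end, Saturday's
- excess of left-handed product over right-handed product in the product at the end, Tuesday's

Keep the books on one molecule, in fractions of the two substrates charged together. Treat the substrates as the limiting reagent: reagent stands at 2.50 equiv on the left-handed substrate, against two equivalents needed for both substrates if one reagent makes one product.

First entry: book the left-handed half to left-handed product. Second entry: send a right-handed molecule to its fork, where it either crosses and ends as left-handed product or leaks into right-handed product.

Read that fork late in zeta, from 2.00 min to 4.00 min, with left-handed product already at 58.1%. Left-handed product gains 15 percentage points and right-handed product 1.7 points, so the odds are 8.76. Against a scatter of 1 point that is rough. Take that whole gain as crossed molecules, and it gives, as a reading, the crossing chance, the share of molecules leaving the right-handed side that end as left-handed product: 89.8%.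

Close the books. Reckon left-handed product as a half plus half the chance and right-handed product as half of what remains, so on these entries, with the substrates used up, the excess equals the crossing chance.

Saturday's has zeta's mol% and equivalents, though at 0.30 M against 0.20 M, so assume the same odds and commit to 89.8%. For Tuesday's, guess that the odds follow the racemization catalyst: they fall to 2.37, giving 70.3%. My reckoning therefore favours Saturday's, higher by 20 points.

The forecast differs in both figures: Saturday's, 86% and 76%, adding “The catalyst scaling is a guess.”

Saturday's ends at 86.4% and Tuesday's at 74.3%, so Saturday's leads.

    reagent + free catalyst + left-handed substrate → free catalyst + left-handed product (k = 276 M⁻² s⁻¹)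
    reagent + free catalyst + right-handed substrate → free catalyst + right-handed product (k = 12.0 M⁻² s⁻¹)
    left-handed substrate + racemization catalyst ⇌ right-handed substrate + racemization catalyst, rate k3*[racemization catalyst]*[left-handed substrate] forward; the back reaction follows from the equilibrium constant (k = 2.85 M⁻¹ s⁻¹)
    free catalyst → spent catalyst A (k = 2.32 × 10⁻⁵ s⁻¹)
    racemization catalyst → spent catalyst B (k = 0.0141 s⁻¹)

The books stay open at 6.00 min: Saturday's still holds 6.35% right-handed substrate, with its racemization catalyst down to 0.624% of its charge, and Tuesday's holds 15.4% right-handed substrate. Apply the chance to the neighbour, Tuesday's with 5 mol% of racemization catalyst. Reckon the odds, by the same guess, at 5.92 and the chance at 85.6%. That flask ends with left-handed product 83.9%, right-handed product 7.31% and an excess of 84.0%.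

The readings stem from a simulated flask for substances that don't exist; noise was put on by code.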